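**Retrosynthetic overview**

1. The target is a (3R,4R)-3,4-dibenzyloxolan-2-one (ring A benzyl on C3, ring B benzyl on C4) whose ring B carries at C5 an (S)-CH(CH2OH)–C(=O)–ring C unit. It is cut last at four O-benzyl groups, then at the ring B C5–CH bond by an enantioconvergent nickel Negishi coupling of a ring B arylzinc with a racemic ring C α-bromoketone.
2. The ring B iodide comes from ortho-iodination of the free ring B phenol. Ring A is joined to the exocyclic CH2 on C3 by rhodium-catalysed conjugate addition of a boronic acid to an α-methylene lactone, then C3 is epimerised to trans.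
3. Feature used: the lactone carbonyl carbon C2 lies between O1 and C3, and C3 carries one exocyclic carbon (the benzylic CH2 of ring A). C2 is therefore CO, and C3 with its exocyclic carbon are the two carbons of a terminal alkyne on the C4 stereocentre, with C5–O1 as the alcohol arm. Palladium cyclocarbonylation of an (R)-2-benzylbut-3-yn-1-ol closes the lactone.
4. The alkynol comes from dihydroferulic acid by oxazolidinone-controlled hydroxymethylation (sets C4), reduction, oxidation and Ohira–Bestmann alkynylation.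
5. Ring formation: only the lactone ring is built (step 9); rings A, B and C are bought as guaiacyl units.

Key step: step 9

Remark: lactone atoms are numbered as in oxolan-2-one (O1, C2 carbonyl, C3, C4, C5); the target is read as 3R,4R in the lactone and S at the side-chain carbon. Assumption: which antipode of the pybox ligand gives the S centre in step 18 is fixed beforehand on a simple model arylzinc, and the route is written for that antipode.

**Route**

Step 1
Reactants: 1 3-(4-hydroxy-3-methoxyphenyl)propanoic acid (dihydroferulic acid)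
Product: 3 3-[3-methoxy-4-(triisopropylsilyloxy)phenyl]propanoic acid, via bis-silyl ester 2 (not isolated)
Conditions: TIPSCl (2.3 equiv), imidazole, DMF, rt; then K2CO3, THF/MeOH/H2O, 0 °C; HCl work-up
Reagents that add atoms: triisopropylsilyl chloride, CC(C)[Si](Cl)(C(C)C)C(C)C
Why: Silyl ether protection of phenol and acid followed by selective solvolysis of the much more labile silyl ester should leave the hindered aryl silyl ether, chosen because it tolerates TiCl4, hydride, mild carbonate and CO/palladium and can later be removed beside benzyl ethers.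

Step 2
Reactants: 3 3-[3-methoxy-4-(triisopropylsilyloxy)phenyl]propanoic acid; 4 (R)-4-benzyl-1,3-oxazolidin-2-one
Product: 6 (R)-4-benzyl-3-{3-[3-methoxy-4-(triisopropylsilyloxy)phenyl]propanoyl}-1,3-oxazolidin-2-one, via mixed pivalic anhydride 5 (not isolated)
Conditions: PivCl, Et3N, THF, −20 °C; then 4, LiCl, −20 °C → rt
Reagents that add atoms: none
Why: N-acylation of the chiral auxiliary through the mixed anhydride under LiCl/Et3N activation is a standard acyl transfer that touches neither the silyl ether nor the arene.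

Step 3
Reactants: 6 (R)-4-benzyl-3-{3-[3-methoxy-4-(triisopropylsilyloxy)phenyl]propanoyl}-1,3-oxazolidin-2-one
Product: 8 (R)-4-benzyl-3-{(2S)-2-(hydroxymethyl)-3-[3-methoxy-4-(triisopropylsilyloxy)phenyl]propanoyl}-1,3-oxazolidin-2-one, via chlorotitanium enolate 7 (not isolated)
Conditions: TiCl4 (1.05 equiv), iPr2NEt (1.1 equiv), CH2Cl2, 0 °C; then 1,3,5-trioxane, TiCl4 (1.05 equiv), 0 °C
Reagents that add atoms: 1,3,5-trioxane, C1OCOCO1
Why: In this auxiliary-controlled hydroxymethylation (aldol-type addition of a titanium enolate to TiCl4-activated formaldehyde) the chelated Z-enolate is attacked on the face away from the benzyl group of the oxazolidinone, which should set the new centre as S, the configuration that becomes 4R of the lactone once the imide carbonyl is turned into the alkyne.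

Step 4
Reactants: 8 (R)-4-benzyl-3-{(2S)-2-(hydroxymethyl)-3-[3-methoxy-4-(triisopropylsilyloxy)phenyl]propanoyl}-1,3-oxazolidin-2-one
Product: 9 (R)-4-benzyl-3-{(2S)-2-[(tert-butyldimethylsilyloxy)methyl]-3-[3-methoxy-4-(triisopropylsilyloxy)phenyl]propanoyl}-1,3-oxazolidin-2-one
Conditions: TBSCl, imidazole, DMF, rt
Reagents that add atoms: tert-butyldimethylsilyl chloride, CC(C)(C)[Si](C)(C)Cl
Why: Silylation of the primary alcohol keeps the two one-carbon arms on the stereocentre distinct before the imide is reduced, since the unprotected 1,3-diol would be achiral.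

Step 5
Reactants: 9 (R)-4-benzyl-3-{(2S)-2-[(tert-butyldimethylsilyloxy)methyl]-3-[3-methoxy-4-(triisopropylsilyloxy)phenyl]propanoyl}-1,3-oxazolidin-2-one
Product: 10 (2R)-2-[(tert-butyldimethylsilyloxy)methyl]-3-[3-methoxy-4-(triisopropylsilyloxy)phenyl]propan-1-ol
Conditions: LiBH4, MeOH (1.1 equiv), THF, 0 °C
Reagents that add atoms: none
Why: Reductive cleavage of the N-acyl oxazolidinone by borohydride attacks the exocyclic carbonyl, releases the auxiliary for recovery and does not enolise the stereocentre.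

Step 6
Reactants: 10 (2R)-2-[(tert-butyldimethylsilyloxy)methyl]-3-[3-methoxy-4-(triisopropylsilyloxy)phenyl]propan-1-ol
Product: 11 (2S)-2-[(tert-butyldimethylsilyloxy)methyl]-3-[3-methoxy-4-(triisopropylsilyloxy)phenyl]propanal
Conditions: Dess–Martin periodinane, pyridine, CH2Cl2, 0 °C → rt
Reagents that add atoms: none
Why: Buffered Dess–Martin oxidation gives the α-branched aldehyde under non-enolising conditions, and the aldehyde is used at once.

Step 7
Reactants: 11 (2S)-2-[(tert-butyldimethylsilyloxy)methyl]-3-[3-methoxy-4-(triisopropylsilyloxy)phenyl]propanal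
Product: 12 (R)-tert-butyl({2-[3-methoxy-4-(triisopropylsilyloxy)benzyl]but-3-yn-1-yl}oxy)dimethylsilane
Conditions: dimethyl (1-diazo-2-oxopropyl)phosphonate, K2CO3, MeOH, 0 °C → rt
Reagents that add atoms: dimethyl (1-diazo-2-oxopropyl)phosphonate, CC(=O)C(=[N+]=[N-])P(=O)(OC)OC
Why: Ohira–Bestmann (Seyferth–Gilbert) homologation converts the aldehyde into the terminal alkyne through an alkylidene carbene 1,2-hydrogen shift under carbonate conditions mild enough that the α-centre and both silyl ethers should be kept.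

Step 8
Reactants: 12 (R)-tert-butyl({2-[3-methoxy-4-(triisopropylsilyloxy)benzyl]but-3-yn-1-yl}oxy)dimethylsilane
Product: 13 (R)-2-[3-methoxy-4-(triisopropylsilyloxy)benzyl]but-3-yn-1-ol
Conditions: CSA (10 mol%), MeOH/CH2Cl2, 0 °C → rt
Reagents that add atoms: none
Why: Acid-catalysed methanolysis removes the primary alkyl silyl ether selectively because the hindered aryl triisopropylsilyl ether is far less acid-labile.

Step 9
Reactants: 13 (R)-2-[3-methoxy-4-(triisopropylsilyloxy)benzyl]but-3-yn-1-ol
Product: 14 (4R)-4-[3-methoxy-4-(triisopropylsilyloxy)benzyl]-3-methylideneoxolan-2-one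
Conditions: PdCl2 (5 mol%), SnCl2 (5 mol%), PPh3 (10 mol%), CO (7 atm), MeCN, 75 °C
Reagents that add atoms: carbon monoxide, [C-]#[O+]
Why: Divalent palladium, the alcohol and CO should give an alkoxycarbonyl–palladium species that adds syn across the tethered triple bond, the acyl carbon bonding to the internal alkyne carbon and palladium ending on the terminal carbon; protonolysis of this vinyl–palladium bond by the acid set free in the first stage releases the exocyclic methylene and returns the catalyst. The closest known reaction type is the PdCl2/SnCl2/phosphine cyclocarbonylation of but-3-yn-1-ols to α-methylene-γ-butyrolactones, applied here to a substrate with one propargylic substituent. The lactone ring closes in a 5-exo-dig mode through the O1–C2 and C2–C3 bonds, CO supplying C2. No stereocentre is formed, and C4, set by the auxiliary in step 3, is a spectator because the medium is neutral. The step needs exo rather than 6-endo insertion, which the two-atom tether between hydroxyl and alkyne secures, and it needs the new double bond to stay exocyclic, which the absence of base and the moderate temperature should secure; the aryl silyl ether and methyl ether are inert to CO and to the weak Lewis acid SnCl2.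

Step 10
Reactants: 14 (4R)-4-[3-methoxy-4-(triisopropylsilyloxy)benzyl]-3-methylideneoxolan-2-one; 15 4-(benzyloxy)-3-methoxyphenylboronic acid
Product: 16 (4R)-3-[4-(benzyloxy)-3-methoxybenzyl]-4-[3-methoxy-4-(triisopropylsilyloxy)benzyl]oxolan-2-one as a mixture of C3 epimers
Conditions: 15 (1.5 equiv), [Rh(cod)OH]2 (2.5 mol%), dioxane/H2O (10:1), 50 °C
Reagents that add atoms: none
Why: In this rhodium-catalysed conjugate addition (Hayashi–Miyaura type) the aryl–rhodium species adds to the exocyclic methylene and water protonates the rhodium enolate, expected mainly anti to the C4 benzyl group (cis lactone), while the base-free hydroxo-rhodium catalyst should avoid migration of the double bond into the ring.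

Step 11
Reactants: 16 (4R)-3-[4-(benzyloxy)-3-methoxybenzyl]-4-[3-methoxy-4-(triisopropylsilyloxy)benzyl]oxolan-2-one as a mixture of C3 epimers
Product: 17 (3R,4R)-3-[4-(benzyloxy)-3-methoxybenzyl]-4-[3-methoxy-4-(triisopropylsilyloxy)benzyl]oxolan-2-one
Conditions: DBU (0.5 equiv), toluene, 80 °C
Reagents that add atoms: none
Why: Base-mediated epimerisation through the lactone enolate should equilibrate C3 to the thermodynamically preferred trans 3,4-dibenzyl arrangement (3R), the C4 centre having no acidic hydrogen.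

Step 12
Reactants: 17 (3R,4R)-3-[4-(benzyloxy)-3-methoxybenzyl]-4-[3-methoxy-4-(triisopropylsilyloxy)benzyl]oxolan-2-one
Product: 18 (3R,4R)-3-[4-(benzyloxy)-3-methoxybenzyl]-4-(4-hydroxy-3-methoxybenzyl)oxolan-2-one
Conditions: TBAF, AcOH, THF, 0 °C
Reagents that add atoms: none
Why: Fluoride desilylation buffered with acetic acid frees only the ring B phenol and leaves the lactone, the benzyl ether and the C3 configuration alone.

Step 13
Reactants: 18 (3R,4R)-3-[4-(benzyloxy)-3-methoxybenzyl]-4-(4-hydroxy-3-methoxybenzyl)oxolan-2-one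
Product: 19 (3R,4R)-3-[4-(benzyloxy)-3-methoxybenzyl]-4-(4-hydroxy-3-iodo-5-methoxybenzyl)oxolan-2-one
Conditions: BnMe3N·ICl2, NaHCO3, CH2Cl2/MeOH, rt
Reagents that add atoms: benzyltrimethylammonium dichloroiodate, C[N+](C)(C)Cc1ccccc1.Cl[I-]Cl
Why: Electrophilic aromatic iodination under bicarbonate conditions is directed by the free phenol to its only open ortho position, C5 of ring B (the other ortho position bears OMe and the para position the benzylic carbon), whereas the dialkoxy ring A needs Lewis acid activation to react with this reagent.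

Step 14
Reactants: 19 (3R,4R)-3-[4-(benzyloxy)-3-methoxybenzyl]-4-(4-hydroxy-3-iodo-5-methoxybenzyl)oxolan-2-one
Product: 20 (3R,4R)-3-[4-(benzyloxy)-3-methoxybenzyl]-4-[4-(benzyloxy)-3-iodo-5-methoxybenzyl]oxolan-2-one
Conditions: BnBr, K2CO3, DMF, rt
Reagents that add atoms: benzyl bromide, BrCc1ccccc1
Why: Williamson etherification masks the phenol before metalation with a group that leaves in the final hydrogenolysis, carbonate being too weak to alkylate the lactone α-carbon.

Step 15
Reactants: 21 3-(benzyloxy)propanoic acid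
Product: 23 3-(benzyloxy)-N-methoxy-N-methylpropanamide, via acyl imidazole 22 (not isolated)
Conditions: CDI, CH2Cl2, rt; then MeNHOMe·HCl, rt
Reagents that add atoms: N,O-dimethylhydroxylamine hydrochloride, CNOC.Cl
Why: Weinreb amide formation through the acyl imidazole is a mild amidation that leaves the benzyl ether untouched.

Step 16
Reactants: 24 1-(benzyloxy)-4-bromo-2-methoxybenzene; 23 3-(benzyloxy)-N-methoxy-N-methylpropanamide
Product: 26 3-(benzyloxy)-1-[4-(benzyloxy)-3-methoxyphenyl]propan-1-one, via aryl Grignard reagent 25 (not isolated)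
Conditions: Mg, THF, 40 °C; then 23, 0 °C; 1 M HCl work-up
Reagents that add atoms: none
Why: Grignard addition to the Weinreb amide stops at the chelated tetrahedral adduct, so the aryl ketone should form without over-addition.

Step 17
Reactants: 26 3-(benzyloxy)-1-[4-(benzyloxy)-3-methoxyphenyl]propan-1-one
Product: 28 rac-3-(benzyloxy)-1-[4-(benzyloxy)-3-methoxyphenyl]-2-bromopropan-1-one, via silyl enol ether 27 (not isolated)
Conditions: TMSOTf, Et3N, CH2Cl2, 0 °C; then NBS, THF, 0 °C
Reagents that add atoms: N-bromosuccinimide, O=C1CCC(=O)N1Br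
Why: Soft enolisation to the silyl enol ether and its electrophilic bromination give the α-bromoketone without a free enolate (no loss of benzyl alcohol) and without ring bromination, and the racemate is what the stereoconvergent coupling requires.

Step 18
Reactants: 20 (3R,4R)-3-[4-(benzyloxy)-3-methoxybenzyl]-4-[4-(benzyloxy)-3-iodo-5-methoxybenzyl]oxolan-2-one; 28 rac-3-(benzyloxy)-1-[4-(benzyloxy)-3-methoxyphenyl]-2-bromopropan-1-one
Product: 31 (3R,4R)-3-[4-(benzyloxy)-3-methoxybenzyl]-4-{4-(benzyloxy)-3-[(2S)-1-(benzyloxy)-3-[4-(benzyloxy)-3-methoxyphenyl]-3-oxopropan-2-yl]-5-methoxybenzyl}oxolan-2-one, via arylmagnesium chloride 29 (not isolated), via arylzinc iodide 30 (not isolated)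
Conditions: iPrMgCl·LiCl, THF, −40 °C; ZnI2, −40 → 0 °C; then 28 (1.5 equiv), NiCl2·glyme (10 mol%), chiral pybox ligand (13 mol%), glyme/THF, −30 °C
Reagents that add atoms: none
Why: After iodine–magnesium exchange and transmetalation to zinc, the enantioconvergent nickel-catalysed Negishi coupling turns both enantiomers of 28 into one planar α-keto radical by bromine abstraction, and the chiral pybox–nickel–aryl complex captures it and reductively eliminates so that the ligand alone should set the new benzylic centre as S, the low temperature and the weakly basic zinc reagent protecting this tertiary α-aryl ketone centre and the lactone.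

Step 19
Reactants: 31 (3R,4R)-3-[4-(benzyloxy)-3-methoxybenzyl]-4-{4-(benzyloxy)-3-[(2S)-1-(benzyloxy)-3-[4-(benzyloxy)-3-methoxyphenyl]-3-oxopropan-2-yl]-5-methoxybenzyl}oxolan-2-one
Product: 32 (3R,4R)-3-(4-hydroxy-3-methoxybenzyl)-4-{4-hydroxy-3-[(2S)-1-hydroxy-3-(4-hydroxy-3-methoxyphenyl)-3-oxopropan-2-yl]-5-methoxybenzyl}oxolan-2-one
Conditions: H2 (1 atm), Pd(OH)2/C, EtOAc/EtOH, rt
Reagents that add atoms: none
Why: Hydrogenolysis of the three aryl benzyl ethers and the one alkyl benzyl ether is neutral, so the epimerisable and dehydration-prone α-aryl β-hydroxy ketone should survive, and the electron-rich aryl ketone is reduced much more slowly than the ethers are cleaved.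

**Compound list**

1 | 3-(4-hydroxy-3-methoxyphenyl)propanoic acid | COc1cc(CCC(=O)O)ccc1O | starting material
2 | triisopropylsilyl 3-[3-methoxy-4-(triisopropylsilyloxy)phenyl]propanoate | COc1cc(CCC(=O)O[Si](C(C)C)(C(C)C)C(C)C)ccc1O[Si](C(C)C)(C(C)C)C(C)C | intermediate
3 | 3-[3-methoxy-4-(triisopropylsilyloxy)phenyl]propanoic acid | COc1cc(CCC(=O)O)ccc1O[Si](C(C)C)(C(C)C)C(C)C | intermediate
4 | (R)-4-benzyl-1,3-oxazolidin-2-one | O=C1N[C@H](Cc2ccccc2)CO1 | starting material
5 | mixed anhydride of 3 with pivalic acid | COc1cc(CCC(=O)OC(=O)C(C)(C)C)ccc1O[Si](C(C)C)(C(C)C)C(C)C | intermediate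
6 | (R)-4-benzyl-3-{3-[3-methoxy-4-(triisopropylsilyloxy)phenyl]propanoyl}-1,3-oxazolidin-2-one | COc1cc(CCC(=O)N2[C@H](Cc3ccccc3)COC2=O)ccc1O[Si](C(C)C)(C(C)C)C(C)C | intermediate
7 | trichlorotitanium Z-enolate of 6 | COc1cc(C/C=C(\O[Ti](Cl)(Cl)Cl)N2[C@H](Cc3ccccc3)COC2=O)ccc1O[Si](C(C)C)(C(C)C)C(C)C | intermediate
8 | (R)-4-benzyl-3-{(2S)-2-(hydroxymethyl)-3-[3-methoxy-4-(triisopropylsilyloxy)phenyl]propanoyl}-1,3-oxazolidin-2-one | COc1cc(C[C@@H](CO)C(=O)N2[C@H](Cc3ccccc3)COC2=O)ccc1O[Si](C(C)C)(C(C)C)C(C)C | intermediate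
9 | (R)-4-benzyl-3-{(2S)-2-[(tert-butyldimethylsilyloxy)methyl]-3-[3-methoxy-4-(triisopropylsilyloxy)phenyl]propanoyl}-1,3-oxazolidin-2-one | COc1cc(C[C@@H](CO[Si](C)(C)C(C)(C)C)C(=O)N2[C@H](Cc3ccccc3)COC2=O)ccc1O[Si](C(C)C)(C(C)C)C(C)C | intermediate
10 | (2R)-2-[(tert-butyldimethylsilyloxy)methyl]-3-[3-methoxy-4-(triisopropylsilyloxy)phenyl]propan-1-ol | COc1cc(C[C@@H](CO[Si](C)(C)C(C)(C)C)CO)ccc1O[Si](C(C)C)(C(C)C)C(C)C | intermediate
11 | (2S)-2-[(tert-butyldimethylsilyloxy)methyl]-3-[3-methoxy-4-(triisopropylsilyloxy)phenyl]propanal | COc1cc(C[C@@H](CO[Si](C)(C)C(C)(C)C)C=O)ccc1O[Si](C(C)C)(C(C)C)C(C)C | intermediate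
12 | (R)-tert-butyl({2-[3-methoxy-4-(triisopropylsilyloxy)benzyl]but-3-yn-1-yl}oxy)dimethylsilane | COc1cc(C[C@@H](CO[Si](C)(C)C(C)(C)C)C#C)ccc1O[Si](C(C)C)(C(C)C)C(C)C | intermediate
13 | (R)-2-[3-methoxy-4-(triisopropylsilyloxy)benzyl]but-3-yn-1-ol | COc1cc(C[C@@H](CO)C#C)ccc1O[Si](C(C)C)(C(C)C)C(C)C | intermediate
14 | (4R)-4-[3-methoxy-4-(triisopropylsilyloxy)benzyl]-3-methylideneoxolan-2-one | C=C1C(=O)OC[C@@H]1Cc1ccc(O[Si](C(C)C)(C(C)C)C(C)C)c(OC)c1 | intermediate
15 | 4-(benzyloxy)-3-methoxyphenylboronic acid | COc1cc(B(O)O)ccc1OCc1ccccc1 | starting material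
16 | (4R)-3-[4-(benzyloxy)-3-methoxybenzyl]-4-[3-methoxy-4-(triisopropylsilyloxy)benzyl]oxolan-2-one (C3 epimer mixture) | COc1cc(CC2C(=O)OC[C@@H]2Cc2ccc(O[Si](C(C)C)(C(C)C)C(C)C)c(OC)c2)ccc1OCc1ccccc1 | intermediate
17 | (3R,4R)-3-[4-(benzyloxy)-3-methoxybenzyl]-4-[3-methoxy-4-(triisopropylsilyloxy)benzyl]oxolan-2-one | COc1cc(C[C@H]2C(=O)OC[C@@H]2Cc2ccc(O[Si](C(C)C)(C(C)C)C(C)C)c(OC)c2)ccc1OCc1ccccc1 | intermediate
18 | (3R,4R)-3-[4-(benzyloxy)-3-methoxybenzyl]-4-(4-hydroxy-3-methoxybenzyl)oxolan-2-one | COc1cc(C[C@H]2C(=O)OC[C@@H]2Cc2ccc(O)c(OC)c2)ccc1OCc1ccccc1 | intermediate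
19 | (3R,4R)-3-[4-(benzyloxy)-3-methoxybenzyl]-4-(4-hydroxy-3-iodo-5-methoxybenzyl)oxolan-2-one | COc1cc(C[C@H]2C(=O)OC[C@@H]2Cc2cc(I)c(O)c(OC)c2)ccc1OCc1ccccc1 | intermediate
20 | (3R,4R)-3-[4-(benzyloxy)-3-methoxybenzyl]-4-[4-(benzyloxy)-3-iodo-5-methoxybenzyl]oxolan-2-one | COc1cc(C[C@H]2C(=O)OC[C@@H]2Cc2cc(I)c(OCc3ccccc3)c(OC)c2)ccc1OCc1ccccc1 | intermediate
21 | 3-(benzyloxy)propanoic acid | OC(=O)CCOCc1ccccc1 | starting material
22 | 3-(benzyloxy)-1-(1H-imidazol-1-yl)propan-1-one | O=C(CCOCc1ccccc1)n1ccnc1 | intermediate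
23 | 3-(benzyloxy)-N-methoxy-N-methylpropanamide | CON(C)C(=O)CCOCc1ccccc1 | intermediate
24 | 1-(benzyloxy)-4-bromo-2-methoxybenzene | COc1cc(Br)ccc1OCc1ccccc1 | starting material
25 | 4-(benzyloxy)-3-methoxyphenylmagnesium bromide | COc1cc([Mg]Br)ccc1OCc1ccccc1 | intermediate
26 | 3-(benzyloxy)-1-[4-(benzyloxy)-3-methoxyphenyl]propan-1-one | COc1cc(C(=O)CCOCc2ccccc2)ccc1OCc1ccccc1 | intermediate
27 | (Z)-trimethylsilyl enol ether of 26 | COc1cc(/C(O[Si](C)(C)C)=C/COCc2ccccc2)ccc1OCc1ccccc1 | intermediate
28 | rac-3-(benzyloxy)-1-[4-(benzyloxy)-3-methoxyphenyl]-2-bromopropan-1-one | COc1cc(C(=O)C(Br)COCc2ccccc2)ccc1OCc1ccccc1 | intermediate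
29 | arylmagnesium chloride (20 with MgCl in place of I) | COc1cc(C[C@H]2C(=O)OC[C@@H]2Cc2cc([Mg]Cl)c(OCc3ccccc3)c(OC)c2)ccc1OCc1ccccc1 | intermediate
30 | arylzinc iodide (20 with ZnI in place of I) | COc1cc(C[C@H]2C(=O)OC[C@@H]2Cc2cc([Zn]I)c(OCc3ccccc3)c(OC)c2)ccc1OCc1ccccc1 | intermediate
31 | (3R,4R)-3-[4-(benzyloxy)-3-methoxybenzyl]-4-{4-(benzyloxy)-3-[(2S)-1-(benzyloxy)-3-[4-(benzyloxy)-3-methoxyphenyl]-3-oxopropan-2-yl]-5-methoxybenzyl}oxolan-2-one | COc1cc(C[C@H]2C(=O)OC[C@@H]2Cc2cc(OC)c(OCc3ccccc3)c([C@@H](COCc3ccccc3)C(=O)c3ccc(OCc4ccccc4)c(OC)c3)c2)ccc1OCc1ccccc1 | intermediate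
32 | (3R,4R)-3-(4-hydroxy-3-methoxybenzyl)-4-{4-hydroxy-3-[(2S)-1-hydroxy-3-(4-hydroxy-3-methoxyphenyl)-3-oxopropan-2-yl]-5-methoxybenzyl}oxolan-2-one | COc1cc(C[C@H]2C(=O)OC[C@@H]2Cc2cc(OC)c(O)c([C@@H](CO)C(=O)c3ccc(O)c(OC)c3)c2)ccc1O | target

**Step count and risks**

Total step count: 19. Longest linear sequence: 16 steps (steps 1–14, 18 and 19 from compound 1); the ring C branch (steps 15–17) joins at step 18.

Steps most likely to fail:

Step 18. The ortho-benzyloxy group on the arylzinc may slow transmetalation and coupling. Benzyl alcohol may be lost from the bromoketone or from its nickel enolate. Catalyst control at the new centre may be incomplete, and the lactone α-position may be deprotonated during the iodine–magnesium exchange. The fallback sets out from 20 and replaces the coupling by auxiliary control and a neutral ketone synthesis. Palladium-catalysed Negishi coupling of 20 with BrZnCH2CO2tBu (Pd2(dba)3, XPhos, THF) should give the tert-butyl arylacetate F1. TFA in CH2Cl2 frees the arylacetic acid F2, which is attached to auxiliary 4 (PivCl, Et3N, LiCl) to give the arylacetyl imide F3. Its chlorotitanium enolate (TiCl4, iPr2NEt) is alkylated with benzyl chloromethyl ether on the face away from the auxiliary benzyl group to give the (S)-benzyloxymethyl imide F4. LiSEt in THF at 0 °C exchanges the auxiliary for the S-ethyl thioester F5. Liebeskind–Srogl coupling of F5 with boronic acid 15 (Pd2(dba)3, tri(2-furyl)phosphine, copper thiophene-2-carboxylate CuTC, THF, 50 °C) forms the aryl ketone without base and comes back to the route at 31.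

Step 9. The palladium may be reduced to inactive metal before turnover, the alkyne may oligomerise, or the exocyclic double bond may migrate into the ring with loss of the C4 configuration. The fallback sets out from acid 3 and builds the lactone without CO. Acylation of (S)-4-benzyl-1,3-oxazolidin-2-one gives the mirror-auxiliary imide F6; the mirror auxiliary is needed because the two arms on the stereocentre exchange roles. Alkylation of its sodium enolate (NaHMDS, THF, −78 °C) with tert-butyl bromoacetate gives the succinate-type imide F7. LiBH4 reduces the imide to the hydroxy ester F8, and catalytic TsOH closes it to the (R)-4-benzyl lactone F9. Aminomethylation of the lactone enolate (LiHMDS, Eschenmoser's salt) gives the Mannich base F10, MeI converts it into the methiodide F11, and elimination with NaHCO3 comes back to the route at 14.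

Step 10. The alkylrhodium intermediate may undergo β-hydride elimination to an arylidene lactone, the double bond may migrate into the ring before addition, or the boronic acid may protodeboronate. The fallback sets out from 14 and uses an organocopper conjugate addition in place of the rhodium–boron system: aryl Grignard reagent 25, made as in step 16, with CuBr·SMe2 in THF at −40 °C, followed by an NH4Cl quench of the magnesium enolate. This comes back to the route at 16 as the same epimer mixture and makes no new compound.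

Further compounds

F1 | step 18 | tert-butyl arylacetate (20 with CH2CO2tBu in place of I) | COc1cc(C[C@H]2C(=O)OC[C@@H]2Cc2cc(OC)c(OCc3ccccc3)c(CC(=O)OC(C)(C)C)c2)ccc1OCc1ccccc1
F2 | step 18 | arylacetic acid (20 with CH2CO2H in place of I) | COc1cc(C[C@H]2C(=O)OC[C@@H]2Cc2cc(OC)c(OCc3ccccc3)c(CC(=O)O)c2)ccc1OCc1ccccc1
F3 | step 18 | arylacetyl imide of F2 with (R)-4-benzyl-1,3-oxazolidin-2-one | COc1cc(C[C@H]2C(=O)OC[C@@H]2Cc2cc(OC)c(OCc3ccccc3)c(CC(=O)N3[C@H](Cc4ccccc4)COC3=O)c2)ccc1OCc1ccccc1
F4 | step 18 | (S)-benzyloxymethyl imide (F3 with CH2OBn on the α-carbon) | COc1cc(C[C@H]2C(=O)OC[C@@H]2Cc2cc(OC)c(OCc3ccccc3)c([C@@H](COCc3ccccc3)C(=O)N3[C@H](Cc4ccccc4)COC3=O)c2)ccc1OCc1ccccc1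
F5 | step 18 | S-ethyl thioester of the (S)-3-(benzyloxy)-2-arylpropanoic acid | COc1cc(C[C@H]2C(=O)OC[C@@H]2Cc2cc(OC)c(OCc3ccccc3)c([C@@H](COCc3ccccc3)C(=O)SCC)c2)ccc1OCc1ccccc1
F6 | step 9 | (S)-4-benzyl-3-{3-[3-methoxy-4-(triisopropylsilyloxy)phenyl]propanoyl}-1,3-oxazolidin-2-one | COc1cc(CCC(=O)N2[C@@H](Cc3ccccc3)COC2=O)ccc1O[Si](C(C)C)(C(C)C)C(C)C
F7 | step 9 | tert-butyl (3R)-3-[(S)-4-benzyl-2-oxo-1,3-oxazolidine-3-carbonyl]-4-[3-methoxy-4-(triisopropylsilyloxy)phenyl]butanoate | COc1cc(C[C@H](CC(=O)OC(C)(C)C)C(=O)N2[C@@H](Cc3ccccc3)COC2=O)ccc1O[Si](C(C)C)(C(C)C)C(C)C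
F8 | step 9 | tert-butyl (3R)-3-(hydroxymethyl)-4-[3-methoxy-4-(triisopropylsilyloxy)phenyl]butanoate | COc1cc(C[C@H](CC(=O)OC(C)(C)C)CO)ccc1O[Si](C(C)C)(C(C)C)C(C)C
F9 | step 9 | (4R)-4-[3-methoxy-4-(triisopropylsilyloxy)benzyl]oxolan-2-one | O=C1C[C@@H](Cc2ccc(O[Si](C(C)C)(C(C)C)C(C)C)c(OC)c2)CO1
F10 | step 9 | (4R)-3-[(dimethylamino)methyl]-4-[3-methoxy-4-(triisopropylsilyloxy)benzyl]oxolan-2-one | CN(C)CC1C(=O)OC[C@@H]1Cc1ccc(O[Si](C(C)C)(C(C)C)C(C)C)c(OC)c1
F11 | step 9 | methiodide of F10 | C[N+](C)(C)CC1C(=O)OC[C@@H]1Cc1ccc(O[Si](C(C)C)(C(C)C)C(C)C)c(OC)c1.[I-]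
F0 | step 10 | none | none
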